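**Plan**

Numbering follows benzofuran (O1, C2, C3, C3a, C7a; C9 = hydroxymethyl carbon, C1' = ipso carbon of the guaiacyl ring, ring A = the benzoate ring). The retrosynthesis cuts O1–C7a (C2 alkoxide plus aryl fluoride), exchanges O1 for boron, then cuts C2–C1' and C3–C3a in one operation.
Enabling feature: the C2–C3 edge of the dihydrofuran ring is a vicinal diarylethane. C2 carries the guaiacyl ring and O1, and C3 carries ring A (through C3a) and C9, which is the 1,2-diarylation pattern of an E-configured B–C2H=C3H–C9H2–O alkene.
Forward order: three fragments are made in parallel and merged without ring formation. Both benzene rings are purchased, and the only ring built, the dihydrofuran, is closed near the end at C7a.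
Stereochemistry: both centres arise in the coupling. The chiral bisphosphine on palladium picks the alkene face, and the anti boron-to-carbon shift on the pure E-alkene fixes C2 relative to C3. Retentive B-to-O oxidation and closure at an sp2 carbon carry this through to trans-(2S,3R).
Design choices: boron carries the rigid mac diol (cis-1,2-dimethylacenaphthylene-1,2-diol; B(mac) = its cyclic ester) rather than pinacol, to hold back direct Suzuki transfer. The C9 oxygen carries TIPS rather than a smaller silyl group, to exclude O-to-O silyl shift during ring closure. KOTf removes bromide from the catalyst.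

Key step: step 8

Assumption: the ligand antipode is assigned by analogy with unsubstituted vinyl borates. (Rp,Rp)-MandyPhos is written for the (1S,2R) series. The sense must be confirmed on the first run, and the equally available mirror-image ligand is used if the opposite sense is found.

**Step 1**
Reactants: 1 4-bromo-2-methoxyphenol
Product: 2 (4-bromo-2-methoxyphenoxy)triisopropylsilane
Conditions: TIPSCl, imidazole, DMF, rt
Reagents that add atoms: chlorotriisopropylsilane, CC(C)[Si](Cl)(C(C)C)C(C)C
Why: Imidazole-promoted O-silylation of a phenol removes the acidic proton before the bromine–lithium exchange, and the hindered TIPS ether should survive aryllithium, perborate and alkoxide conditions; no stereocentre is involved.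

**Step 2**
Reactants: 3 propargyl alcohol
Product: 4 triisopropyl(prop-2-yn-1-yloxy)silane
Conditions: TIPSCl, imidazole, CH2Cl2, 0 °C to rt
Reagents that add atoms: chlorotriisopropylsilane, CC(C)[Si](Cl)(C(C)C)C(C)C
Why: Standard silylation of a primary alcohol; TIPS is chosen because in step 10 a C2 alkoxide sits 1,3 to this oxygen, and a silyl shift would free the C9 oxygen for a competing five-membered closure on C7a.

**Step 3**
Reactants: 5 acenaphthoquinone
Product: 6 cis-1,2-dimethyl-1,2-dihydroacenaphthylene-1,2-diol (meso, mac diol)
Conditions: AlMe3 (3 equiv), toluene, 0 °C to rt; aq. Rochelle salt; recrystallisation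
Reagents that add atoms: trimethylaluminium, C[Al](C)C
Why: Twofold 1,2-addition of an organoaluminium reagent to a 1,2-diketone; the second methyl should approach anti to the bulky aluminium alkoxide left by the first, which places both hydroxyls cis, and any trans diol cannot chelate boron and is removed by crystallisation.

**Step 4**
Reactants: 4 triisopropyl(prop-2-yn-1-yloxy)silane; 7 catecholborane; 6 mac diol
Product: 9 (E)-3-(triisopropylsilyloxy)prop-1-enylboronic acid mac ester, via catechol ester 8 (not isolated)
Conditions: 7 (1.1 equiv), Cy2BH (10 mol %), THF, rt; then 6 (1.1 equiv), rt; aq. NaHCO3 wash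
Reagents that add atoms: none
Why: Dialkylborane-catalysed hydroboration of a terminal alkyne puts boron on the terminal carbon by syn addition, which fixes the E geometry, and the labile aryloxy ligands of 8 are then exchanged for the chelating di-tertiary diol (boronic ester transesterification).

**Step 5**
Reactants: 10 4-fluoro-3-methoxybenzoic acid
Product: 11 methyl 4-fluoro-3-methoxybenzoate
Conditions: MeOH, H2SO4 (cat.), reflux
Reagents that add atoms: methanol, CO
Why: Fischer esterification installs the methyl ester of the target, which is also the para activator for the later fluoride displacement.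

**Step 6**
Reactants: 11 methyl 4-fluoro-3-methoxybenzoate
Product: 12 methyl 4-fluoro-3-methoxy-5-(4,4,5,5-tetramethyl-1,3,2-dioxaborolan-2-yl)benzoate
Conditions: B2pin2 (1.0 equiv), [Ir(OMe)(cod)]2 (1.5 mol %), dtbpy (3 mol %), THF, 65 °C
Reagents that add atoms: bis(pinacolato)diboron, CC1(C)OB(OC1(C)C)B1OC(C)(C)C(C)(C)O1
Why: Iridium-catalysed aromatic C–H borylation is sterically governed: in benzoate numbering C2–H lies between ester and methoxy and C6–H is ortho to the ester, whereas C5–H has only fluorine as ortho neighbour and is the most acidic, so boron should enter at C5.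

**Step 7**
Reactants: 12 methyl 4-fluoro-3-methoxy-5-(pinacolboryl)benzoate
Product: 13 methyl 3-bromo-4-fluoro-5-methoxybenzoate
Conditions: CuBr2 (3 equiv), MeOH/H2O (1:1), 80 °C
Reagents that add atoms: copper(II) bromide, [Cu+2].[Br-].[Br-]
Why: Copper(II)-mediated ipso-bromodeboronation replaces boron by bromine at the same carbon, a position that electrophilic bromination (directed para to methoxy) cannot reach, and it leaves ester and C–F untouched.

**Step 8**
Reactants: 2 (4-bromo-2-methoxyphenoxy)triisopropylsilane; 9 (E)-3-(triisopropylsilyloxy)prop-1-enylboronic acid mac ester; 13 methyl 3-bromo-4-fluoro-5-methoxybenzoate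
Product: 16 methyl 4-fluoro-3-methoxy-5-{(1S,2R)-1-[3-methoxy-4-(triisopropylsilyloxy)phenyl]-1-B(mac)-3-(triisopropylsilyloxy)propan-2-yl}benzoate, via aryllithium 14 (not isolated), via lithium borate 15 (not isolated)
Conditions: 2 (1.0 equiv), t-BuLi (2.0 equiv), Et2O, −78 °C; 9 (1.05 equiv), −78 °C to rt; evaporate; 13 (1.0 equiv), Pd(OAc)2 (3 mol %), (Rp,Rp)-MandyPhos (3.6 mol %), KOTf (2.5 equiv), THF, 45 °C
Reagents that add atoms: tert-butyllithium, [Li]C(C)(C)C (supplies the lithium of 14 and 15; none of its atoms remains in 16)
Why: Bromine–lithium exchange on 2 gives 14, which adds to the vacant boron orbital of 9 to form borate 15, while oxidative addition of 13 to the bisphosphine–Pd(0) complex and bromide abstraction by KOTf leave a cationic arylpalladium(II) species that binds the C2=C3 π bond. Coordination triggers a 1,2-metallate shift in which the guaiacyl group leaves boron and bonds to C2 on the face opposite palladium (C2–C1'), palladium becomes σ-bound to C3, and reductive elimination with retention makes C3–C3a; no ring is closed. The closest known reaction is the enantioselective palladium-catalysed conjunctive cross-coupling of alkenylboron ate complexes with aryl electrophiles, in its variant for β-substituted alkenyl mac boronates. C3 is controlled by the ligand, which decides the alkene face that palladium occupies, and C2 by the stereospecific anti shift on the geometrically pure E-alkene, so net anti 1,2-diarylation gives the (1S,2R) isomer that maps onto the trans ring after retentive oxidation. The shift must outrun direct boron-to-palladium transfer (Suzuki products), which the rigid, hindered mac diol disfavours, while the electron-rich guaiacyl group migrates readily and the electron-poor bromide, flanked only by fluorine, adds quickly to Pd(0). The chelating ligand leaves no free site at the C3–Pd stage for β-hydride or β-silyloxy elimination, the slight excess of 9 over 14 keeps free aryllithium away from the ester, and the C–F bond is inert to the catalyst.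

**Step 9**
Reactants: 16 secondary benzylic mac boronate
Product: 17 methyl 4-fluoro-3-{(1S,2R)-1-hydroxy-1-[3-methoxy-4-(triisopropylsilyloxy)phenyl]-3-(triisopropylsilyloxy)propan-2-yl}-5-methoxybenzoate
Conditions: NaBO3·4H2O (5 equiv), THF/H2O (1:1), rt
Reagents that add atoms: sodium perborate (used as tetrahydrate), [Na+].[O-]OB=O
Why: Boronate oxidation proceeds by peroxide addition to boron and migration of C2 from boron to oxygen with retention, so (S)-C2 is carried over, and perborate is mild enough for the methyl ester and the aryl silyl ether.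

**Step 10**
Reactants: 17 fluoro alcohol
Product: 18 methyl (2S,3R)-7-methoxy-2-[3-methoxy-4-(triisopropylsilyloxy)phenyl]-3-(triisopropylsilyloxymethyl)-2,3-dihydrobenzofuran-5-carboxylate (trans)
Conditions: KHMDS (1.05 equiv), THF (0.02 M), 0 °C to 40 °C
Reagents that add atoms: none
Why: Intramolecular SNAr: the C2 potassium alkoxide adds to C7a, the para ester stabilises the Meisenheimer intermediate and fluoride leaves as insoluble KF; no bond at C2 or C3 is broken, so the configuration set in step 8 appears as the trans ring, and the hindered TIPS groups should resist migration.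

**Step 11**
Reactants: 18 bis-TIPS ether
Product: 19 Curlignan, methyl (2S,3R)-2-(4-hydroxy-3-methoxyphenyl)-3-(hydroxymethyl)-7-methoxy-2,3-dihydrobenzofuran-5-carboxylate
Conditions: TBAF (3 equiv), AcOH (3 equiv), THF, 0 °C to rt
Reagents that add atoms: none
Why: Fluoride cleaves both Si–O bonds, and the acetic acid buffer keeps the liberated phenol protonated, so the 4-hydroxybenzyl aryl ether does not open to a quinone methide and the ester is not saponified; the stereocentres are untouched.

**Compound list**

1 | 4-bromo-2-methoxyphenol | COc1cc(Br)ccc1O | starting material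
2 | (4-bromo-2-methoxyphenoxy)triisopropylsilane | COc1cc(Br)ccc1O[Si](C(C)C)(C(C)C)C(C)C | intermediate
3 | propargyl alcohol | C#CCO | starting material
4 | triisopropyl(prop-2-yn-1-yloxy)silane | C#CCO[Si](C(C)C)(C(C)C)C(C)C | intermediate
5 | acenaphthoquinone | O=C1C(=O)c2cccc3cccc1c23 | starting material
6 | cis-1,2-dimethyl-1,2-dihydroacenaphthylene-1,2-diol (meso, mac diol) | C[C@]1(O)c2cccc3cccc(c23)[C@@]1(C)O | intermediate
7 | catecholborane | B1Oc2ccccc2O1 | starting material
8 | (E)-3-(triisopropylsilyloxy)prop-1-enylboronic acid catechol ester (not isolated) | CC(C)[Si](C(C)C)(C(C)C)OC/C=C/B1Oc2ccccc2O1 | intermediate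
9 | (E)-3-(triisopropylsilyloxy)prop-1-enylboronic acid mac ester | CC(C)[Si](C(C)C)(C(C)C)OC/C=C/B1O[C@@]2(C)c3cccc4cccc(c34)[C@@]2(C)O1 | intermediate
10 | 4-fluoro-3-methoxybenzoic acid | COc1cc(C(=O)O)ccc1F | starting material
11 | methyl 4-fluoro-3-methoxybenzoate | COC(=O)c1ccc(F)c(OC)c1 | intermediate
12 | methyl 4-fluoro-3-methoxy-5-(pinacolboryl)benzoate | COC(=O)c1cc(OC)c(F)c(c1)B1OC(C)(C)C(C)(C)O1 | intermediate
13 | methyl 3-bromo-4-fluoro-5-methoxybenzoate | COC(=O)c1cc(Br)c(F)c(OC)c1 | intermediate
14 | 3-methoxy-4-(triisopropylsilyloxy)phenyllithium (not isolated) | [Li]c1ccc(O[Si](C(C)C)(C(C)C)C(C)C)c(OC)c1 | intermediate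
15 | lithium aryl(alkenyl)borate of 9 and 14 (not isolated; configuration at boron not defined) | [Li+].COc1cc(ccc1O[Si](C(C)C)(C(C)C)C(C)C)[B-]1(/C=C/CO[Si](C(C)C)(C(C)C)C(C)C)O[C@@]2(C)c3cccc4cccc(c34)[C@@]2(C)O1 | intermediate
16 | (1S,2R) secondary benzylic mac boronate, boron on C2 | COC(=O)c1cc(OC)c(F)c(c1)[C@H](CO[Si](C(C)C)(C(C)C)C(C)C)[C@@H](c1ccc(O[Si](C(C)C)(C(C)C)C(C)C)c(OC)c1)B1O[C@@]2(C)c3cccc4cccc(c34)[C@@]2(C)O1 | intermediate
17 | (1S,2R) fluoro alcohol | COC(=O)c1cc(OC)c(F)c(c1)[C@H](CO[Si](C(C)C)(C(C)C)C(C)C)[C@@H](c1ccc(O[Si](C(C)C)(C(C)C)C(C)C)c(OC)c1)O | intermediate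
18 | (2S,3R) bis-TIPS dihydrobenzofuran | COC(=O)c1cc(OC)c2c(c1)[C@H](CO[Si](C(C)C)(C(C)C)C(C)C)[C@@H](c1ccc(O[Si](C(C)C)(C(C)C)C(C)C)c(OC)c1)O2 | intermediate
19 | Curlignan | COC(=O)c1cc(OC)c2c(c1)[C@H](CO)[C@@H](c1ccc(O)c(OC)c1)O2 | target

**Step count**

Total step count: 11. Longest linear sequence: 7 (steps 5, 6, 7, 8, 9, 10, 11, from 10).

**Steps most likely to fail**

**Step 8.** Direct boron-to-palladium transfer may overtake the metallate shift on this β-substituted alkene. β-Silyloxy or β-hydride elimination may drain the C3–Pd intermediate. Facial selectivity may also be poor.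

The fallback sets out from 13 and 14 and returns at 17. It builds C2–C3 by an auxiliary-controlled aldol instead of the two aryl bonds.
- Palladium-catalysed coupling of 13 with the Reformatsky reagent of tert-butyl bromoacetate gives methyl 3-(2-tert-butoxy-2-oxoethyl)-4-fluoro-5-methoxybenzoate F1.
- TFA frees [2-fluoro-3-methoxy-5-(methoxycarbonyl)phenyl]acetic acid F2.
- DCC/DMAP joins F2 to (S)-4-benzyloxazolidin-2-one to give the N-arylacetyl imide F3.
- Quenching 14 with DMF gives 3-methoxy-4-(triisopropylsilyloxy)benzaldehyde F4.
- Enolisation of F3 with Bu2BOTf/Et3N and addition of F4 (Evans syn aldol) should give the (2S,3S) syn aldol adduct F5. Its two centres have the spatial arrangement of C3 and C2 in 17.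
- NaBH4 in THF/H2O removes the auxiliary reductively, without touching the benzoate, to give the (1S,2R) 1,3-diol F6.
- Selective silylation of the primary hydroxyl (TIPSCl, imidazole, 0 °C) gives 17.

**Step 10.** Addition to the only moderately activated, doubly ortho-substituted fluoroarene may be slow. That would let silyl transfer, attack on the ester or fluoride-induced desilylation compete.

The fallback sets out from 15 and returns at 18. It takes O1 from ring A instead of from boron.
- Commercial methyl 3-bromo-4-hydroxy-5-methoxybenzoate is protected (MOMCl, i-Pr2NEt) as methyl 3-bromo-5-methoxy-4-(methoxymethoxy)benzoate F7.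
- F7 is coupled with 15 under the conditions of step 8 to give the (1S,2R) MOM-protected mac boronate F8.
- Perborate oxidation gives the (1S,2R) MOM-protected benzylic alcohol F9.
- TFA in CH2Cl2 at 0 °C ionises the electron-rich benzylic alcohol and unmasks the ring A phenol oxygen, which captures the cation. The C2 configuration is lost on the way, but it is reset anti to the CH2OTIPS group by the intact C3 centre, giving trans 18.

**Step 4.** Ligand exchange at boron may stall, the moisture-sensitive catechol ester may hydrolyse during handling, or regiocontrol next to the propargylic oxygen may erode.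

The fallback sets out from 4 and returns at 9, passing through isolable boron compounds.
- Hydroboration of 4 with pinacolborane (Cp2ZrHCl cat., Et3N cat.) gives (E)-3-(triisopropylsilyloxy)prop-1-enylboronic acid pinacol ester F10.
- Oxidative removal of pinacol (NaIO4, NH4OAc, acetone/H2O) gives (E)-3-(triisopropylsilyloxy)prop-1-enylboronic acid F11.
- Condensation of F11 with 6 over MgSO4 in CH2Cl2 gives 9.

**Further compounds**

F1 | step 8 | methyl 3-(2-tert-butoxy-2-oxoethyl)-4-fluoro-5-methoxybenzoate | COC(=O)c1cc(OC)c(F)c(c1)CC(=O)OC(C)(C)C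
F2 | step 8 | [2-fluoro-3-methoxy-5-(methoxycarbonyl)phenyl]acetic acid | COC(=O)c1cc(OC)c(F)c(c1)CC(=O)O
F3 | step 8 | N-arylacetyl imide of (S)-4-benzyloxazolidin-2-one | COC(=O)c1cc(OC)c(F)c(c1)CC(=O)N1[C@@H](Cc2ccccc2)COC1=O
F4 | step 8 | 3-methoxy-4-(triisopropylsilyloxy)benzaldehyde | COc1cc(C=O)ccc1O[Si](C(C)C)(C(C)C)C(C)C
F5 | step 8 | (2S,3S) syn aldol adduct | COC(=O)c1cc(OC)c(F)c(c1)[C@H](C(=O)N1[C@@H](Cc2ccccc2)COC1=O)[C@@H](c1ccc(O[Si](C(C)C)(C(C)C)C(C)C)c(OC)c1)O
F6 | step 8 | (1S,2R) 1,3-diol | COC(=O)c1cc(OC)c(F)c(c1)[C@H](CO)[C@@H](c1ccc(O[Si](C(C)C)(C(C)C)C(C)C)c(OC)c1)O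
F7 | step 10 | methyl 3-bromo-5-methoxy-4-(methoxymethoxy)benzoate | COC(=O)c1cc(Br)c(OCOC)c(OC)c1
F8 | step 10 | (1S,2R) MOM-protected mac boronate | COC(=O)c1cc(OC)c(OCOC)c(c1)[C@H](CO[Si](C(C)C)(C(C)C)C(C)C)[C@@H](c1ccc(O[Si](C(C)C)(C(C)C)C(C)C)c(OC)c1)B1O[C@@]2(C)c3cccc4cccc(c34)[C@@]2(C)O1
F9 | step 10 | (1S,2R) MOM-protected benzylic alcohol | COC(=O)c1cc(OC)c(OCOC)c(c1)[C@H](CO[Si](C(C)C)(C(C)C)C(C)C)[C@@H](c1ccc(O[Si](C(C)C)(C(C)C)C(C)C)c(OC)c1)O
F10 | step 4 | (E)-3-(triisopropylsilyloxy)prop-1-enylboronic acid pinacol ester | CC(C)[Si](C(C)C)(C(C)C)OC/C=C/B1OC(C)(C)C(C)(C)O1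
F11 | step 4 | (E)-3-(triisopropylsilyloxy)prop-1-enylboronic acid | CC(C)[Si](C(C)C)(C(C)C)OC/C=C/B(O)O
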